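## Retrosynthetic overview

- **Feature:** The open chain C7–C8–C8'–C7' links the two benzene rings, and its central C8–C8' bond joins two CH(CH3) carbons in a threo relation. If C7 and C7' are both imagined as carboxyl carbons, the two halves become identical. The core is then C2-symmetric (2S,3S)-2,3-dimethylsuccinic acid, a propionate dimer.
- **Disconnections (retro order):** phenol O–Si and C7 O–acetyl; C7–veratryl (aryl metal plus α-methyl aldehyde, Felkin–Anh); C7' carbonyl to CH2 and C7'–guaiacyl (aryl Grignard plus trans-anhydride); C8–C8' (oxidative dimerisation of an auxiliary-bearing propionate enolate).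
- **Rings:** Neither benzene ring is built, since both enter as aryl bromides. The only ring closed is the five-membered anhydride in step 3, a temporary device that is opened again in step 5. The chain grows in the sequence C8–C8', C7'–aryl, C7–aryl.
- **Stereo:** C8 and C8' arise together from two (R)-4-benzyloxazolidinones in the dimerisation. C7 is relayed from C8 in the aldehyde arylation.

Key step: step 1

Remark: lignan numbering is used (C7 = acetoxy-bearing benzylic carbon, C8 and C8' = methyl-bearing carbons, C7' = benzylic CH2). The SMILES is read as 7R,8S,8'R, that is 7,8-syn and 8,8'-threo. The differing descriptors at C8 and C8' reflect only a change in CIP priorities.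

## Route

Step 1
Reactants: 1 (R)-4-benzyl-3-propionyloxazolidin-2-one (two equivalents, one for each half of the product)
Product: 4 (2S,3S)-1,4-bis[(R)-4-benzyl-2-oxooxazolidin-3-yl]-2,3-dimethylbutane-1,4-dione, via lithium Z-enolate 2 (not isolated), via trichlorotitanium Z-enolate 3 (not isolated)
Conditions: LiN(i-Pr)2 (LDA, commercial solution, 1.05 equiv), THF, −78 °C; TiCl4 (1.1 equiv, in CH2Cl2), −78 °C → rt; aq NH4Cl; crystallisation or chromatography
Reagents that add atoms: none
Why: LDA gives the chelated Z-enolate 2, TiCl4 converts it into the titanium enolate 3, and inner-sphere electron transfer from the enolate to tetravalent titanium (which leaves as trivalent TiCl3) produces an α-carbonyl radical, or its titanium-bound equivalent, that bonds through its α-carbon to the α-carbon of a second enolate, so the C8–C8' bond forms between two carbons of the same polarity. The closest known reaction type is the oxidative homocoupling of metal enolates of chiral 3-acyloxazolidin-2-ones with TiCl4, CuCl2 or PhI(OAc)2, which leads to 2,3-disubstituted succinic acid derivatives. The union is intermolecular and no ring is closed. Both new stereocentres (C8 and C8') are controlled by the C4 benzyl group of the (R)-auxiliary, which covers one face of each planar chelated α-carbon and leaves open the face used in Evans alkylations, so each carbon becomes S. The selectivity needed is diastereofacial at both partners: the S,R isomer would need one partner, and the R,R isomer both, to react on the covered face, and because all three isomers carry two homochiral auxiliaries they are diastereomers that can be separated at this stage. Cross-selectivity does not arise because the partners are identical, and the small methyl substituent keeps the crowded bond formation feasible.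

Step 2
Reactants: 4 (2S,3S)-bis-imide
Product: 6 (2S,3S)-2,3-dimethylsuccinic acid, via bis-peroxy acid 5 (not isolated)
Conditions: LiOH·H2O, 30% aq H2O2, THF/H2O, 0 °C; aq Na2SO3; extract auxiliary (CH2Cl2); HCl to pH 2, extract (EtOAc, NaCl-saturated)
Reagents that add atoms: hydrogen peroxide, OO
Why: In this lithium hydroperoxide cleavage of N-acyloxazolidinones the small, strongly nucleophilic but weakly basic hydroperoxide anion attacks the exocyclic imide carbonyls next to the branched α-carbons without epimerising C8/C8' at 0 °C, sulfite then reduces the peroxy acid groups of 5, and the auxiliary is recovered before acidification.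

Step 3
Reactants: 6 (2S,3S)-2,3-dimethylsuccinic acid
Product: 7 (3S,4S)-3,4-dimethyldihydrofuran-2,5-dione (trans-2,3-dimethylsuccinic anhydride)
Conditions: AcCl (neat, excess), 45 °C; evaporate, used crude or after short-path distillation
Reagents that add atoms: none
Why: Dehydrative cyclisation of a succinic acid with acetyl chloride closes the five-membered anhydride without base and with only volatile co-products, so both α-stereocentres stay untouched and the trans ring, which keeps the C2 axis, should be obtained.

Step 4
Reactants: 8 4-bromo-2-methoxyphenol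
Product: 9 (4-bromo-2-methoxyphenoxy)triisopropylsilane
Conditions: TIPSCl, imidazole, DMF, rt
Reagents that add atoms: triisopropylsilyl chloride, CC(C)[Si](Cl)(C(C)C)C(C)C
Why: Imidazole-promoted silylation masks the acidic phenol before metalation, and the bulky aryl triisopropylsilyl ether is chosen because it tolerates Grignard formation, trifluoroacetic acid, borane and organotitanium reagents yet is cleaved by fluoride.

Step 5
Reactants: 7 trans-(3S,4S)-anhydride; 9 (4-bromo-2-methoxyphenoxy)triisopropylsilane
Product: 11 (2S,3S)-4-[3-methoxy-4-(triisopropylsilyloxy)phenyl]-2,3-dimethyl-4-oxobutanoic acid, via arylmagnesium bromide 10 (not isolated)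
Conditions: 9, Mg turnings (iodine-activated), THF, 40 °C; cannulated slowly into 7 (1.0 equiv), THF, −78 °C; quench at −78 °C with 1 M HCl
Reagents that add atoms: none
Why: In this acylation of a Grignard reagent by a cyclic anhydride the C2 axis of 7 interchanges its two carbonyl groups, so attack at one or the other gives the same keto acid with no need for regiocontrol, while inverse addition at −78 °C and the low electrophilicity of the electron-rich aryl ketone carboxylate hold back a second addition and enolisation at C8'.

Step 6
Reactants: 11 γ-keto acid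
Product: 14 (2S,3R)-4-[3-methoxy-4-(triisopropylsilyloxy)phenyl]-2,3-dimethylbutanoic acid, via hydroxy acid 12 (not isolated), via gamma-lactone 13 (not isolated)
Conditions: Et3SiH (4 equiv), CF3CO2H/CH2Cl2, 0 °C → rt
Reagents that add atoms: none
Why: In this ionic hydrogenation of an electron-rich aryl ketone, hydride transfer to the protonated ketone gives 12, which ionises (reversibly parked as lactone 13) to a benzylic cation stabilised by the para silyloxy group and accepts a second hydride, while the carboxylic acid, the aryl silyl ether and both methyl-bearing centres stay as they are (C8' changes descriptor from S to R only because the priorities change).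

Step 7
Reactants: 14 (2S,3R)-acid
Product: 15 (2S,3R)-4-[3-methoxy-4-(triisopropylsilyloxy)phenyl]-2,3-dimethylbutan-1-ol
Conditions: BH3·THF, THF, 0 °C → rt; H2O work-up
Reagents that add atoms: none
Why: Chemoselective borane reduction of a carboxylic acid through its acyloxyborane runs under non-basic conditions, so C8 is not epimerised and the aryl silyl and methyl ethers are untouched.

Step 8
Reactants: 15 (2S,3R)-alcohol
Product: 16 (2S,3R)-4-[3-methoxy-4-(triisopropylsilyloxy)phenyl]-2,3-dimethylbutanal
Conditions: Dess–Martin periodinane, CH2Cl2, 0 °C → rt; used without storage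
Reagents that add atoms: none
Why: Dess–Martin oxidation stops at the aldehyde under nearly neutral conditions, which protects the epimerisable α-methyl centre C8.

Step 9
Reactants: 16 (2S,3R)-aldehyde; 17 4-bromo-1,2-dimethoxybenzene (4-bromoveratrole)
Product: 20 (1R,2S,3R)-1-(3,4-dimethoxyphenyl)-4-[3-methoxy-4-(triisopropylsilyloxy)phenyl]-2,3-dimethylbutan-1-ol, via 3,4-dimethoxyphenyllithium 18 (not isolated), via aryltitanium triisopropoxide 19 (not isolated)
Conditions: 17, n-BuLi, THF, −78 °C; ClTi(Oi-Pr)3, −78 → −30 °C; 16, −78 → −20 °C; H2O, filtration through Celite; chromatography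
Reagents that add atoms: none
Why: Bromine–lithium exchange and transmetalation give a weakly basic, bulky aryltitanium reagent that adds in the Felkin–Anh sense, with the sec-alkyl C8' branch perpendicular to the carbonyl and the aryl group approaching anti to it past the C8 hydrogen (Si face), so the 7,8-syn (7R) alcohol should predominate and the minor C7 epimer is removed by chromatography.

Step 10
Reactants: 20 7,8-syn benzylic alcohol
Product: 21 (1R,2S,3R)-1-(3,4-dimethoxyphenyl)-4-[3-methoxy-4-(triisopropylsilyloxy)phenyl]-2,3-dimethylbutyl acetate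
Conditions: Ac2O, pyridine, DMAP (cat.), CH2Cl2, 0 °C → rt
Reagents that add atoms: acetic anhydride, CC(=O)OC(C)=O
Why: DMAP-catalysed acylation esterifies the secondary benzylic alcohol at oxygen under basic conditions, so the C7–O bond is never broken and the configuration is retained.

Step 11
Reactants: 21 silyl-protected acetate
Product: 22 (1R,2S,3R)-1-(3,4-dimethoxyphenyl)-4-(4-hydroxy-3-methoxyphenyl)-2,3-dimethylbutyl acetate (target CNP0118842.1)
Conditions: Bu4NF, AcOH, THF, 0 °C; chromatography on neutral silica
Reagents that add atoms: none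
Why: Fluoride-induced cleavage of the aryl silyl ether is fast at 0 °C, and the acetic acid buffer protonates the phenoxide as it forms, so the acid- and base-sensitive benzylic acetate is neither hydrolysed nor transferred.

## Compound list

1 | (R)-4-benzyl-3-propionyloxazolidin-2-one | CCC(=O)N1[C@H](Cc2ccccc2)COC1=O | starting material
2 | lithium (Z)-enolate of 1 | C/C=C(\[O-])N1[C@H](Cc2ccccc2)COC1=O.[Li+] | intermediate
3 | trichlorotitanium (Z)-enolate of 1 | C/C=C(\O[Ti](Cl)(Cl)Cl)N1[C@H](Cc2ccccc2)COC1=O | intermediate
4 | (2S,3S)-1,4-bis[(R)-4-benzyl-2-oxooxazolidin-3-yl]-2,3-dimethylbutane-1,4-dione | O=C1OC[C@@H](Cc2ccccc2)N1C(=O)[C@@H](C)[C@H](C)C(=O)N1[C@H](Cc2ccccc2)COC1=O | intermediate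
5 | (2S,3S)-2,3-dimethylbutanediperoxoic acid | OOC(=O)[C@@H](C)[C@H](C)C(=O)OO | intermediate
6 | (2S,3S)-2,3-dimethylsuccinic acid | OC(=O)[C@@H](C)[C@H](C)C(=O)O | intermediate
7 | (3S,4S)-3,4-dimethyldihydrofuran-2,5-dione | O=C1[C@@H](C)[C@H](C)C(=O)O1 | intermediate
8 | 4-bromo-2-methoxyphenol | COc1cc(Br)ccc1O | starting material
9 | (4-bromo-2-methoxyphenoxy)triisopropylsilane | COc1cc(Br)ccc1O[Si](C(C)C)(C(C)C)C(C)C | intermediate
10 | [3-methoxy-4-(triisopropylsilyloxy)phenyl]magnesium bromide | COc1cc([Mg]Br)ccc1O[Si](C(C)C)(C(C)C)C(C)C | intermediate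
11 | (2S,3S)-4-[3-methoxy-4-(triisopropylsilyloxy)phenyl]-2,3-dimethyl-4-oxobutanoic acid | COc1cc(C(=O)[C@@H](C)[C@H](C)C(=O)O)ccc1O[Si](C(C)C)(C(C)C)C(C)C | intermediate
12 | (2S,3S)-4-hydroxy-4-[3-methoxy-4-(triisopropylsilyloxy)phenyl]-2,3-dimethylbutanoic acid (C4 epimers) | COc1cc(C(O)[C@@H](C)[C@H](C)C(=O)O)ccc1O[Si](C(C)C)(C(C)C)C(C)C | intermediate
13 | (3S,4S)-5-[3-methoxy-4-(triisopropylsilyloxy)phenyl]-3,4-dimethyldihydrofuran-2(3H)-one (C5 epimers) | COc1cc(C2[C@@H](C)[C@H](C)C(=O)O2)ccc1O[Si](C(C)C)(C(C)C)C(C)C | intermediate
14 | (2S,3R)-4-[3-methoxy-4-(triisopropylsilyloxy)phenyl]-2,3-dimethylbutanoic acid | COc1cc(C[C@@H](C)[C@H](C)C(=O)O)ccc1O[Si](C(C)C)(C(C)C)C(C)C | intermediate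
15 | (2S,3R)-4-[3-methoxy-4-(triisopropylsilyloxy)phenyl]-2,3-dimethylbutan-1-ol | COc1cc(C[C@@H](C)[C@H](C)CO)ccc1O[Si](C(C)C)(C(C)C)C(C)C | intermediate
16 | (2S,3R)-4-[3-methoxy-4-(triisopropylsilyloxy)phenyl]-2,3-dimethylbutanal | COc1cc(C[C@@H](C)[C@H](C)C=O)ccc1O[Si](C(C)C)(C(C)C)C(C)C | intermediate
17 | 4-bromo-1,2-dimethoxybenzene | COc1ccc(Br)cc1OC | starting material
18 | 3,4-dimethoxyphenyllithium | COc1ccc([Li])cc1OC | intermediate
19 | (3,4-dimethoxyphenyl)titanium triisopropoxide | COc1ccc([Ti](OC(C)C)(OC(C)C)OC(C)C)cc1OC | intermediate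
20 | (1R,2S,3R)-1-(3,4-dimethoxyphenyl)-4-[3-methoxy-4-(triisopropylsilyloxy)phenyl]-2,3-dimethylbutan-1-ol | COc1cc(C[C@@H](C)[C@H](C)[C@@H](O)c2ccc(OC)c(OC)c2)ccc1O[Si](C(C)C)(C(C)C)C(C)C | intermediate
21 | (1R,2S,3R)-1-(3,4-dimethoxyphenyl)-4-[3-methoxy-4-(triisopropylsilyloxy)phenyl]-2,3-dimethylbutyl acetate | COc1cc(C[C@@H](C)[C@H](C)[C@@H](OC(C)=O)c2ccc(OC)c(OC)c2)ccc1O[Si](C(C)C)(C(C)C)C(C)C | intermediate
22 | (1R,2S,3R)-1-(3,4-dimethoxyphenyl)-4-(4-hydroxy-3-methoxyphenyl)-2,3-dimethylbutyl acetate | COc1cc(C[C@@H](C)[C@H](C)[C@@H](OC(C)=O)c2ccc(OC)c(OC)c2)ccc1O | target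

## Step count

- Total step count: 11
- Longest linear sequence: 10 (steps 1–3 and 5–11, counted from 1)

## Steps most likely to fail

**Step 1.** The radical-type coupling may stall. The enolate may decay by loss of the auxiliary as the mixture warms, or facial selectivity at one partner may be poor.

The fallback forms the same C8–C8' bond by a polar, stereospecific displacement and sets out from 1.
- Commercial benzyl (S)-lactate is treated with Tf2O and 2,6-lutidine (CH2Cl2, −78 °C) to give benzyl (S)-2-(trifluoromethylsulfonyloxy)propanoate F1.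
- Enolate 2 (from 1, LDA, THF, −78 °C) displaces the triflate with inversion, an Evans alkylation with a secondary α-triflyloxy ester. This gives benzyl (2S,3S)-4-[(R)-4-benzyl-2-oxooxazolidin-3-yl]-2,3-dimethyl-4-oxobutanoate F2. The auxiliary sets one centre and the SN2 inversion sets the other.
- LiOH/H2O2 cleaves only the imide, through 4-(benzyloxy)-2,3-dimethyl-4-oxobutaneperoxoic acid F3. Na2SO3 reduces F3 in the flask to the half ester (2S,3S)-4-(benzyloxy)-2,3-dimethyl-4-oxobutanoic acid F4.
- Hydrogenolysis (H2, Pd/C, EtOAc) then returns to the route at diacid 6.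

**Step 5.** The Grignard reagent may add a second time to the liberated ketone. The carbon next to the new ketone may also epimerise under the basic conditions.

The fallback sets out from 7.
- MeNH(OMe)·HCl and pyridine (CH2Cl2, 0 °C) open the anhydride, again at either equivalent carbonyl, to give (2S,3S)-4-[methoxy(methyl)amino]-2,3-dimethyl-4-oxobutanoic acid F5.
- The acid is deprotonated with i-PrMgCl (1 equiv, THF, −20 °C), and Grignard reagent 10 is then added to the N-methoxy-N-methyl amide (Weinreb ketone synthesis).
- The adduct stays chelated to magnesium and releases the ketone only on acidic quench. Neither over-addition nor enolisation can therefore occur before the route is rejoined at keto acid 11.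

**Step 9.** Facial selectivity may be poor, because the bias between the methyl group and the sec-alkyl branch is only steric.

The fallback sets C7 by reagent-controlled reduction instead of addition and sets out from acid 14.
- Coupling with MeNH(OMe)·HCl (EDC·HCl, i-Pr2NEt, CH2Cl2) gives (2S,3R)-N-methoxy-4-[3-methoxy-4-(triisopropylsilyloxy)phenyl]-N,2,3-trimethylbutanamide F6.
- Aryllithium 18 (THF, −78 °C) converts F6 into (2S,3R)-1-(3,4-dimethoxyphenyl)-4-[3-methoxy-4-(triisopropylsilyloxy)phenyl]-2,3-dimethylbutan-1-one F7.
- Corey–Bakshi–Shibata reduction with (S)-Me-CBS and BH3·SMe2 (toluene, −20 °C) treats the aryl group as the large substituent. It should deliver the (7R) alcohol against the intrinsic Felkin preference of the ketone, rejoining the route at 20.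
- Unwanted C7 epimer from step 9 can be fed into the same sequence by Dess–Martin oxidation to F7.

## Further compounds

F1 | step 1 | benzyl (S)-2-(trifluoromethylsulfonyloxy)propanoate | C[C@H](OS(=O)(=O)C(F)(F)F)C(=O)OCc1ccccc1
F2 | step 1 | benzyl (2S,3S)-4-[(R)-4-benzyl-2-oxooxazolidin-3-yl]-2,3-dimethyl-4-oxobutanoate | O=C(OCc1ccccc1)[C@@H](C)[C@H](C)C(=O)N1[C@H](Cc2ccccc2)COC1=O
F3 | step 1 | (2S,3S)-4-(benzyloxy)-2,3-dimethyl-4-oxobutaneperoxoic acid | O=C(OCc1ccccc1)[C@@H](C)[C@H](C)C(=O)OO
F4 | step 1 | (2S,3S)-4-(benzyloxy)-2,3-dimethyl-4-oxobutanoic acid | O=C(OCc1ccccc1)[C@@H](C)[C@H](C)C(=O)O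
F5 | step 5 | (2S,3S)-4-[methoxy(methyl)amino]-2,3-dimethyl-4-oxobutanoic acid | CON(C)C(=O)[C@@H](C)[C@H](C)C(=O)O
F6 | step 9 | (2S,3R)-N-methoxy-4-[3-methoxy-4-(triisopropylsilyloxy)phenyl]-N,2,3-trimethylbutanamide | COc1cc(C[C@@H](C)[C@H](C)C(=O)N(C)OC)ccc1O[Si](C(C)C)(C(C)C)C(C)C
F7 | step 9 | (2S,3R)-1-(3,4-dimethoxyphenyl)-4-[3-methoxy-4-(triisopropylsilyloxy)phenyl]-2,3-dimethylbutan-1-one | COc1cc(C[C@@H](C)[C@H](C)C(=O)c2ccc(OC)c(OC)c2)ccc1O[Si](C(C)C)(C(C)C)C(C)C
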